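The lactone ring (O1, C2 carbonyl, C3 methyl-bearing, C4 diarylmethyl-bearing, C5 methylene) is cut at C2–C3 and C4–C5, the two ring C–C bonds on either side of the C5–O1–C2 unit. This exposes that unit as a carbonyl ylide and the trans C3/C4 pair as an (E)-crotonoyl alkene. One (3+2) cycloaddition of the parent ylide, released in the flask from a chloromethyl silylmethyl ether by fluoride, onto an N-crotonoyl camphorsultam closes the oxolane ring and sets both stereocentres. Later the ether CH2 next to the methyl-bearing carbon is oxidised to the lactone carbonyl, and the acyl group is built up to the bis(3,4,5-trimethoxyphenyl)methyl group by two separate aryl transfers and a deoxygenation.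

Key step: step 3

Remark: compounds 1, 2, 4, 5 and 11 are taken as commercial, and the facial sense of the auxiliary in step 3 is assumed from the usual model for additions to s-cis N-enoyl-(2R)-bornane-10,2-sultams (attack on the Cα-Re face).

Step 1
Reactants: 1 (trimethylsilyl)methanol; 2 paraformaldehyde
Product: 3 chloromethyl (trimethylsilyl)methyl ether
Conditions: HCl (g), CH2Cl2, 0 °C; dry over CaCl2, distil
Reagents that add atoms: hydrogen chloride, Cl
Why: Chloromethylation of an alcohol (hemiformal formation, then displacement of the protonated hydroxyl by chloride) is the standard way to a chloromethyl ether; no stereocentre is involved.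

Step 2
Reactants: 4 (2R)-bornane-10,2-sultam; 5 (E)-but-2-enoyl chloride
Product: 6 (2R)-N-[(E)-but-2-enoyl]bornane-10,2-sultam
Conditions: NaH, toluene, 0 °C to rt; recrystallise
Reagents that add atoms: none
Why: N-Acylation of the sodium salt of the sultam by the acid chloride should give the crystalline enoyl imide with the (E)-geometry carried over unchanged.

Step 3
Reactants: 6 (2R)-N-[(E)-but-2-enoyl]bornane-10,2-sultam; 3 chloromethyl (trimethylsilyl)methyl ether
Product: 8 (2R)-N-[(3S,4S)-4-methyltetrahydrofuran-3-carbonyl]bornane-10,2-sultam, via carbonyl ylide 7 (not isolated)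
Conditions: CsF, MeCN, rt; 3 in excess, added slowly; minor diastereomer removed by crystallisation or chromatography
Reagents that add atoms: none
Why: Fluoride attacks silicon of 3 and chloride leaves in a 1,3-elimination that releases the nonstabilised carbonyl ylide 7, a C–O–C 1,3-dipole, which is trapped by the electron-poor alkene of 6 in a 1,3-dipolar (3+2) cycloaddition; the closest known type is the cycloaddition of silicon-derived nonstabilised carbonyl and azomethine ylides to acrylic dipolarophiles. The oxolane ring is closed by a concerted suprafacial [π4s+π2s] addition in which both C–C bonds (C2–C3 and C4–C5 of the oxolane) form in the same step. The trans relation of C3 and C4 follows from the (E)-geometry of the crotonoyl unit, because the addition is stereospecific. The absolute configuration is controlled by the auxiliary: in the s-cis enoyl conformer with C=O anti to SO2, a sulfonyl oxygen and the bornane framework screen the Cα-Si face, so the dipole should add to the Cα-Re (Cβ-Si) face and give (3S,4S). The step needs only diastereofacial selectivity, since the symmetrical dipole raises no regiochemical question and the activated C=C is the only dipolarophile offered.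

Step 4
Reactants: 8 (2R)-N-[(3S,4S)-4-methyltetrahydrofuran-3-carbonyl]bornane-10,2-sultam
Product: 9 (3S,4S)-4-methyltetrahydrofuran-3-carboxylic acid
Conditions: LiOH, H2O2, THF/H2O, 0 °C; Na2SO3; recover 4 by extraction; HCl to pH 2
Reagents that add atoms: hydrogen peroxide (as LiOOH), OO
Why: Hydroperoxide attacks the exocyclic imide carbonyl selectively (peroxide cleavage of an N-acyl auxiliary), which should free the acid without epimerising C3 and return the sultam.

Step 5
Reactants: 9 (3S,4S)-4-methyltetrahydrofuran-3-carboxylic acid
Product: 10 (3S,4S)-4-methyl-5-oxotetrahydrofuran-3-carboxylic acid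
Conditions: RuCl3 (cat.), NaIO4, CCl4/MeCN/H2O, rt
Reagents that add atoms: sodium periodate (oxygen delivered through RuO4), [Na+].[O-]I(=O)(=O)=O
Why: Catalytic RuO4 oxidises an ether α-CH2 to a lactone carbonyl; C2–H is deactivated inductively and sterically by the neighbouring carboxyl-bearing carbon, so oxidation should occur at C5 next to the methyl-bearing carbon, and no stereocentre is touched.

Step 6
Reactants: 10 (3S,4S)-4-methyl-5-oxotetrahydrofuran-3-carboxylic acid; 11 3,4,5-trimethoxyphenylmagnesium bromide
Product: 13 (3S,4S)-3-methyl-4-(3,4,5-trimethoxybenzoyl)dihydrofuran-2(3H)-one, via acid chloride 12 (not isolated)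
Conditions: (COCl)2, cat. DMF, CH2Cl2, 0 °C to rt, evaporate; then 11 (1.0 equiv) premixed with ZnCl2 (THF, 0 °C), Pd(PPh3)4 (cat.), THF, 0 °C to rt
Reagents that add atoms: none
Why: The acid chloride forms without base, so its α-stereocentre is not put at risk, and the arylzinc chloride made from 11 and ZnCl2 transfers exactly one aryl group to the acyl–palladium species (Negishi acylation); the nonbasic organozinc does not add to the new ketone or the lactone and does not enolise the ketone, so the reaction should stop at 13 with both ring stereocentres intact.

Step 7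
Reactants: 13 (3S,4S)-3-methyl-4-(3,4,5-trimethoxybenzoyl)dihydrofuran-2(3H)-one; 11 3,4,5-trimethoxyphenylmagnesium bromide
Product: 14 (3S,4S)-4-[hydroxybis(3,4,5-trimethoxyphenyl)methyl]-3-methyldihydrofuran-2(3H)-one
Conditions: 11 (1.2 equiv) premixed with anhydrous CeCl3 (THF, −78 °C); add 13, −78 °C; aq. NH4Cl at −78 °C
Reagents that add atoms: none
Why: The aryl ketone is far more electrophilic than the lactone, and the weakly basic arylcerium reagent should add once by 1,2-addition (organocerium addition to an enolisable ketone) at −78 °C without enolising 13 towards C4 or opening the lactone; the new carbinol carbon carries two identical aryl groups and is not a stereocentre.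

Step 8
Reactants: 14 (3S,4S)-4-[hydroxybis(3,4,5-trimethoxyphenyl)methyl]-3-methyldihydrofuran-2(3H)-one
Product: 15 peperomin C, (3S,4S)-4-[bis(3,4,5-trimethoxyphenyl)methyl]-3-methyldihydrofuran-2(3H)-one
Conditions: Et3SiH, CF3CO2H, CH2Cl2, 0 °C to rt
Reagents that add atoms: none
Why: The tertiary, doubly benzylic alcohol ionises in acid to a diaryl-stabilised cation that is reduced by hydride transfer from the silane (ionic hydrogenation), which does not involve the two ring stereocentres.

Compound list
1 | (trimethylsilyl)methanol | C[Si](C)(C)CO | starting material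
2 | paraformaldehyde (formaldehyde unit shown) | C=O | starting material
3 | chloromethyl (trimethylsilyl)methyl ether | C[Si](C)(C)COCCl | intermediate
4 | (2R)-bornane-10,2-sultam, (3aS,6R,7aR)-camphorsultam | CC1(C)[C@@H]2CC[C@]13CS(=O)(=O)N[C@@H]3C2 | starting material
5 | (E)-but-2-enoyl chloride (crotonyl chloride) | C/C=C/C(=O)Cl | starting material
6 | (2R)-N-[(E)-but-2-enoyl]bornane-10,2-sultam | CC1(C)[C@@H]2CC[C@]13CS(=O)(=O)N(C(=O)/C=C/C)[C@@H]3C2 | intermediate
7 | carbonyl ylide (formaldehyde O-methylide), not isolated | [CH2-][O+]=C | intermediate
8 | (2R)-N-[(3S,4S)-4-methyltetrahydrofuran-3-carbonyl]bornane-10,2-sultam (3,4-trans) | CC1(C)[C@@H]2CC[C@]13CS(=O)(=O)N(C(=O)[C@@H]4COC[C@H]4C)[C@@H]3C2 | intermediate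
9 | (3S,4S)-4-methyltetrahydrofuran-3-carboxylic acid | OC(=O)[C@@H]1COC[C@H]1C | intermediate
10 | (3S,4S)-4-methyl-5-oxotetrahydrofuran-3-carboxylic acid | OC(=O)[C@@H]1COC(=O)[C@H]1C | intermediate
11 | 3,4,5-trimethoxyphenylmagnesium bromide (THF solution) | COc1cc([Mg]Br)cc(OC)c1OC | starting material
12 | (3S,4S)-4-methyl-5-oxotetrahydrofuran-3-carbonyl chloride, not isolated | ClC(=O)[C@@H]1COC(=O)[C@H]1C | intermediate
13 | (3S,4S)-3-methyl-4-(3,4,5-trimethoxybenzoyl)dihydrofuran-2(3H)-one | COc1cc(C(=O)[C@@H]2COC(=O)[C@H]2C)cc(OC)c1OC | intermediate
14 | (3S,4S)-4-[hydroxybis(3,4,5-trimethoxyphenyl)methyl]-3-methyldihydrofuran-2(3H)-one | COc1cc(C(O)(c2cc(OC)c(OC)c(OC)c2)[C@@H]2COC(=O)[C@H]2C)cc(OC)c1OC | intermediate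
15 | peperomin C, (3S,4S)-4-[bis(3,4,5-trimethoxyphenyl)methyl]-3-methyldihydrofuran-2(3H)-one | COc1cc(C(c2cc(OC)c(OC)c(OC)c2)[C@@H]2COC(=O)[C@H]2C)cc(OC)c1OC | target

Total step count: 8. Longest linear sequence: 7 (steps 2 to 8, from sultam 4).

Steps most likely to fail

Step 3. The short-lived ylide may discriminate poorly between the two faces of the enoyl sultam, or favour the face opposite to the assumed one, so that 8 cannot be obtained as one diastereomer. The fallback moves control of the absolute configuration from the auxiliary to a resolution. It sets out from 3: ylide 7 is generated with CsF in MeCN in the presence of commercial benzyl (E)-but-2-enoate and should give racemic benzyl trans-4-methyltetrahydrofuran-3-carboxylate F1. Preparative chromatography on a chiral stationary phase would then give benzyl (3S,4S)-4-methyltetrahydrofuran-3-carboxylate F2. Hydrogenolysis (H2, Pd/C, EtOAc) comes back to the route at 9.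

Step 5. Oxidation may also occur at the C2 methylene next to the carboxyl-bearing carbon and give a mixture of regioisomeric lactones. The fallback changes the element of regiocontrol from the weak inductive bias of the free acid to steric shielding by the auxiliary. It sets out from 8, which is oxidised with RuCl3/NaIO4 while the bulky and more strongly withdrawing N-acyl sultam still screens C2, to give (2R)-N-[(3S,4S)-4-methyl-5-oxotetrahydrofuran-3-carbonyl]bornane-10,2-sultam F3. Cleavage with LiOH/H2O2 then comes back to the route at 10.

Step 7. The aryl-metal may attack the lactone carbonyl as well, or the ketone may enolise and expel the ring oxygen by β-elimination (ring opening) instead of undergoing addition. The fallback avoids any organometallic addition to the ketone and also the cationic reduction that follows it. It sets out from 13, which is condensed with p-toluenesulfonyl hydrazide (MeOH, 60 °C) to give the N-tosylhydrazone of ketone 13 F4. Base-mediated reductive coupling of F4 with 3,4,5-trimethoxyphenylboronic acid (K2CO3, dioxane, 110 °C) should form the diarylmethyl C–H centre directly and comes back to the route at 15, so that 14 and step 8 are bypassed.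

Further compounds
F1 | step 3 | benzyl trans-4-methyltetrahydrofuran-3-carboxylate, racemate (both enantiomers shown) | O=C(OCc1ccccc1)[C@@H]1COC[C@H]1C.O=C(OCc1ccccc1)[C@H]1COC[C@@H]1C
F2 | step 3 | benzyl (3S,4S)-4-methyltetrahydrofuran-3-carboxylate | O=C(OCc1ccccc1)[C@@H]1COC[C@H]1C
F3 | step 5 | (2R)-N-[(3S,4S)-4-methyl-5-oxotetrahydrofuran-3-carbonyl]bornane-10,2-sultam | CC1(C)[C@@H]2CC[C@]13CS(=O)(=O)N(C(=O)[C@@H]4COC(=O)[C@H]4C)[C@@H]3C2
F4 | step 7 | N-tosylhydrazone of ketone 13 (C=N geometry not defined) | COc1cc(C(=NNS(=O)(=O)c2ccc(C)cc2)[C@@H]2COC(=O)[C@H]2C)cc(OC)c1OC
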